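The route rests on cutting two bonds at adjacent carbons of ring A of the isocoumarin: the diaryl ether bond C8–O and the bond from C8a to the lactone carbonyl C1. This vicinal pair is read as the two carbons of a C8≡C8a aryne. In one operation the hindered ring B phenoxide adds to C8 and the resulting C8a anion picks up CO2. This delivers the ether and the carboxylic acid together, with no ring formed. The precursor is a ring A silylaryl triflate (silicon on C8, triflate on C8a). It already carries the hept-1-ynyl arm on C4a (future C4, C3 and pentyl) and a benzyl ether on O6.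

Key step: step 7

Remarks
- Locants C1–C8a are isocoumarin locants and are used for ring A from the start. Primed locants follow olivetolic acid (C1' bears the carboxyl group, O2', O4', C5' the ether oxygen, C6' the pentyl chain).
- The target has no stereocentre and no configured double bond, so no step has to set configuration.
- Assumption: 4-(benzyloxy)phenol, 1-heptyne and olivetolic acid are purchased.
- Precursor design: silicon and triflate can sit either way round on C8/C8a, since both isomers release the same aryne 16. Triflate is placed on C8a because its oxygen is then para to O6. The ring therefore comes from 4-(benzyloxy)phenol through a symmetrical dibromide. This avoids a statistical mono-protection and a cross-coupling at a triflate beside silicon, and it leaves silicon on the open C8. The carbon skeleton, the O6 ether and the two aryne carbons are as the disconnection requires.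
- Medium of the key step: KF/18-crown-6 in THF is preferred to CsF in MeCN, because MeCN is acidic enough to protonate the aryl anion. The phenoxide is made with KH so that only H2 is formed beside it.

Step 1
Reactants: 1 4-(benzyloxy)phenol
Product: 2 4-(benzyloxy)-2,6-dibromophenol
Conditions: NBS (2.05 equiv), i-Pr2NH (20 mol %), CH2Cl2, dark, 0 °C to rt
Reagents that add atoms: N-bromosuccinimide, O=C1CCC(=O)N1Br
Why: Amine-catalysed ortho-selective electrophilic bromination of a phenol with NBS: the para position is occupied by the benzyloxy group and the free hydroxyl outranks the ether as director, so both bromines enter next to OH and the product stays symmetrical.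

Step 2
Reactants: 2 4-(benzyloxy)-2,6-dibromophenol
Product: 6 4-(benzyloxy)-2-bromo-6-(trimethylsilyl)phenyl trifluoromethanesulfonate, via silyl ether 3 (not isolated), via aryllithium 4 (not isolated), via lithium phenoxide 5 (not isolated)
Conditions: HMDS, THF, 70 °C, then evaporate; n-BuLi (1.05 equiv), THF, −78 °C; Tf2O (1.2 equiv), −78 to 0 °C
Reagents that add atoms: hexamethyldisilazane, C[Si](C)(C)N[Si](C)(C)C; trifluoromethanesulfonic anhydride, O=S(=O)(OS(=O)(=O)C(F)(F)F)C(F)(F)F; n-butyllithium, [Li]CCCC (supplies only the lithium of 4 and 5)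
Why: Standard one-flask route from 2-bromophenols to silylaryl triflates (O-silylation, bromine–lithium exchange, retro-Brook 1,3-shift of silicon from O to C, O-triflation): the two bromines are equivalent, exchange outruns any attack on the benzyl ether at −78 °C, and the anionic phenoxide 5 resists a second exchange, so one equivalent of n-BuLi desymmetrises the ring.

Step 3
Reactants: 6 4-(benzyloxy)-2-bromo-6-(trimethylsilyl)phenyl trifluoromethanesulfonate; 7 1-heptyne
Product: 8 4-(benzyloxy)-2-(hept-1-yn-1-yl)-6-(trimethylsilyl)phenyl trifluoromethanesulfonate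
Conditions: Pd(PhCN)2Cl2 (3 mol %), [HP(t-Bu)3]BF4 (6 mol %), CuI (2 mol %), i-Pr2NH, 1,4-dioxane, degassed, rt
Reagents that add atoms: none
Why: Sonogashira coupling under the room-temperature P(t-Bu)3 conditions for aryl bromides: this ligand favours C–Br over C–OTf, the triflate is further shielded by two ortho groups and deactivated by the para benzyloxy donor, the bromide lies meta to that donor and ortho to the withdrawing triflate, and without fluoride the C–Si bond is untouched.

Step 4
Reactants: 9 olivetolic acid
Product: 10 benzyl 2,4-bis(benzyloxy)-6-pentylbenzoate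
Conditions: BnBr (3.5 equiv), K2CO3 (4 equiv), DMF, rt then 60 °C
Reagents that add atoms: benzyl bromide, BrCc1ccccc1
Why: Carboxylate alkylation followed by Williamson etherification; the ester forms first at room temperature, which removes the risk of decarboxylation before the hydrogen-bonded 2'-OH is benzylated on warming.

Step 5
Reactants: 10 benzyl 2,4-bis(benzyloxy)-6-pentylbenzoate
Product: 11 benzyl 4,6-bis(benzyloxy)-3-bromo-2-pentylbenzoate (bromine on C5')
Conditions: NBS (1.05 equiv), MeCN, dark, 0 °C to rt
Reagents that add atoms: N-bromosuccinimide, O=C1CCC(=O)N1Br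
Why: Electrophilic aromatic bromination: C5' is para to O2' and ortho to O4', whereas C3' is wedged between two benzyloxy groups, which is the preference that 2,4-dialkoxy-6-alkylbenzoates generally show in halogenation.

Step 6
Reactants: 11 benzyl 4,6-bis(benzyloxy)-3-bromo-2-pentylbenzoate
Product: 13 benzyl 4,6-bis(benzyloxy)-3-hydroxy-2-pentylbenzoate (ring B phenol, hydroxyl on C5'), via pinacol boronate 12 (not isolated)
Conditions: PdCl2(MeCN)2 (3 mol %), SPhos (12 mol %), HBpin (2 equiv), Et3N (3 equiv), 1,4-dioxane, 90 °C; then 30% H2O2, aq NaOH, THF, 0 °C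
Reagents that add atoms: pinacolborane, CC1(C)OBOC1(C)C (boron group of 12); hydrogen peroxide, OO (phenol oxygen of 13)
Why: Miyaura-type palladium-catalysed borylation with pinacolborane, for which the SPhos system accepts electron-rich bromides with two ortho substituents, followed by standard peroxide oxidation of the C–B bond (1,2-aryl shift from boron to oxygen); the doubly flanked benzyl ester survives the short, cold basic treatment.

Step 7
Reactants: 8 4-(benzyloxy)-2-(hept-1-yn-1-yl)-6-(trimethylsilyl)phenyl trifluoromethanesulfonate; 13 benzyl 4,6-bis(benzyloxy)-3-hydroxy-2-pentylbenzoate; 14 carbon dioxide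
Product: 19 4-(benzyloxy)-2-{4,6-bis(benzyloxy)-3-[(benzyloxy)carbonyl]-2-pentylphenoxy}-6-(hept-1-yn-1-yl)benzoic acid, via potassium phenoxide 15 (not isolated), via aryne 16 (not isolated), via aryl anion 17 (not isolated), via potassium carboxylate 18 (not isolated)
Conditions: 13, KH (1.0 equiv), THF, 0 °C; then 18-crown-6 (3 equiv), spray-dried KF (3 equiv), CO2 (1 atm), slow addition of 8 (1.3 equiv), THF, 0 °C to rt; 1 M HCl work-up
Reagents that add atoms: carbon dioxide (14), O=C=O; potassium hydride, [H-].[K+] (supplies only the counter-ion of 15, 17 and 18)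
Why: Proposed new method: fluoride attacks the unhindered silicon on C8 of 8, triflate leaves C8a and aryne 16 is released slowly; the crown-separated, proton-free phenoxide 15 adds through oxygen to C8, and the C8a aryl anion 17, which meets no acidic partner in dry THF, is carboxylated by dissolved CO2 to carboxylate 18, protonated to 19 on work-up. The closest known reaction types are the three-component coupling of arynes, amines and CO2 to anthranilic acids, the fluoride-mediated O-arylation of phenols by silylaryl triflates, and the xanthone synthesis in which the aryl anion born from phenoxide addition to an aryne is caught by a neighbouring ester carbonyl; what is new is an oxygen nucleophile combined with external CO2. No ring is closed and no stereocentre is created. The selectivity needed is regiochemical, oxygen to C8 and carbon to C8a: the alkynyl group on C4a is slim, so its help is mainly inductive, the sp carbon widening the aryne angle at the remote C8 and stabilising charge on the adjacent C8a, while the doubly ortho-substituted phenoxide also prefers the carbon next to C7–H; the O6 ether, meta to C8 and para to C8a, pulls only weakly the other way. Chemoselectivity is secured by the substrate as well: both ortho positions and the para position of 15 are substituted, so Kolbe–Schmitt C-carboxylation is shut off, its hemicarbonate with CO2 forms reversibly, and the ring B ester is meta to the ether oxygen and cannot be reached by the anion. A regioisomeric acid would hold its carboxyl group on C8, not next to the alkyne, could not lactonise in step 8 and would be removed there by a basic wash.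

Step 8
Reactants: 19 4-(benzyloxy)-2-{4,6-bis(benzyloxy)-3-[(benzyloxy)carbonyl]-2-pentylphenoxy}-6-(hept-1-yn-1-yl)benzoic acid
Product: 20 benzyl 4,6-bis(benzyloxy)-3-{[6-(benzyloxy)-1-oxo-3-pentyl-1H-isochromen-8-yl]oxy}-2-pentylbenzoate
Conditions: Ph3PAuNTf2 (5 mol %), CH2Cl2, rt; aq NaHCO3 wash
Reagents that add atoms: none
Why: Cycloisomerisation of a 2-alkynylbenzoic acid by a cationic monovalent gold π-acid, 6-endo-dig: the carboxyl oxygen attacks the alkyne carbon that bears the pentyl chain, the same closure that ortho-(alk-1-ynyl)benzoates undergo with this catalyst, because under non-basic conditions that distal carbon, conjugated through ring A with the carboxyl group, carries the larger positive character, and protodeauration then frees the pyranone.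

Step 9
Reactants: 20 benzyl 4,6-bis(benzyloxy)-3-{[6-(benzyloxy)-1-oxo-3-pentyl-1H-isochromen-8-yl]oxy}-2-pentylbenzoate
Product: 21 4,6-dihydroxy-3-[(6-hydroxy-1-oxo-3-pentyl-1H-isochromen-8-yl)oxy]-2-pentylbenzoic acid (CNP0439913.0)
Conditions: H2 (1 atm), 10% Pd/C, EtOAc, rt, stopped after uptake of 4 equiv H2; filter, concentrate below 30 °C
Reagents that add atoms: none
Why: Catalytic hydrogenolysis of three aryl benzyl ethers and one benzyl ester, neutral and cool enough for the decarboxylation-prone 2,4-dihydroxybenzoic acid; O-benzyl cleavage is much faster than saturation of the trisubstituted, conjugated C3=C4 enol-lactone bond, so monitored hydrogen uptake should leave the isocoumarin intact.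

Compound list
1 | 4-(benzyloxy)phenol | Oc1ccc(OCc2ccccc2)cc1 | starting material
2 | 4-(benzyloxy)-2,6-dibromophenol | Oc1c(Br)cc(OCc2ccccc2)cc1Br | intermediate
3 | [4-(benzyloxy)-2,6-dibromophenoxy]trimethylsilane (formed in the flask) | C[Si](C)(C)Oc1c(Br)cc(OCc2ccccc2)cc1Br | intermediate
4 | [5-(benzyloxy)-3-bromo-2-(trimethylsilyloxy)phenyl]lithium (formed in the flask) | C[Si](C)(C)Oc1c(Br)cc(OCc2ccccc2)cc1[Li] | intermediate
5 | lithium 4-(benzyloxy)-2-bromo-6-(trimethylsilyl)phenoxide (formed in the flask) | [Li+].[O-]c1c(Br)cc(OCc2ccccc2)cc1[Si](C)(C)C | intermediate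
6 | 4-(benzyloxy)-2-bromo-6-(trimethylsilyl)phenyl trifluoromethanesulfonate | C[Si](C)(C)c1cc(OCc2ccccc2)cc(Br)c1OS(=O)(=O)C(F)(F)F | intermediate
7 | 1-heptyne | CCCCCC#C | starting material
8 | 4-(benzyloxy)-2-(hept-1-yn-1-yl)-6-(trimethylsilyl)phenyl trifluoromethanesulfonate (aryne precursor) | CCCCCC#Cc1cc(OCc2ccccc2)cc([Si](C)(C)C)c1OS(=O)(=O)C(F)(F)F | intermediate
9 | olivetolic acid (2,4-dihydroxy-6-pentylbenzoic acid) | CCCCCc1cc(O)cc(O)c1C(=O)O | starting material
10 | benzyl 2,4-bis(benzyloxy)-6-pentylbenzoate | CCCCCc1cc(OCc2ccccc2)cc(OCc2ccccc2)c1C(=O)OCc1ccccc1 | intermediate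
11 | benzyl 4,6-bis(benzyloxy)-3-bromo-2-pentylbenzoate | CCCCCc1c(Br)c(OCc2ccccc2)cc(OCc2ccccc2)c1C(=O)OCc1ccccc1 | intermediate
12 | benzyl 4,6-bis(benzyloxy)-2-pentyl-3-(4,4,5,5-tetramethyl-1,3,2-dioxaborolan-2-yl)benzoate (formed in the flask) | CCCCCc1c(B2OC(C)(C)C(C)(C)O2)c(OCc2ccccc2)cc(OCc2ccccc2)c1C(=O)OCc1ccccc1 | intermediate
13 | benzyl 4,6-bis(benzyloxy)-3-hydroxy-2-pentylbenzoate (ring B phenol; the 5-hydroxy compound in olivetolate numbering) | CCCCCc1c(O)c(OCc2ccccc2)cc(OCc2ccccc2)c1C(=O)OCc1ccccc1 | intermediate
14 | carbon dioxide | O=C=O | starting material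
15 | potassium phenoxide of 13 (formed in the flask) | [K+].CCCCCc1c([O-])c(OCc2ccccc2)cc(OCc2ccccc2)c1C(=O)OCc1ccccc1 | intermediate
16 | 5-(benzyloxy)-3-(hept-1-yn-1-yl)-1,2-didehydrobenzene, the C8≡C8a aryne (formed in the flask) | CCCCCC#CC1=CC(OCc2ccccc2)=CC#C1 | intermediate
17 | potassium salt of the C8a aryl anion of the diaryl ether (formed in the flask) | [K+].CCCCCC#Cc1cc(OCc2ccccc2)cc(Oc2c(OCc3ccccc3)cc(OCc3ccccc3)c(C(=O)OCc3ccccc3)c2CCCCC)[c-]1 | intermediate
18 | potassium salt of acid 19 (formed in the flask) | [K+].CCCCCC#Cc1cc(OCc2ccccc2)cc(Oc2c(OCc3ccccc3)cc(OCc3ccccc3)c(C(=O)OCc3ccccc3)c2CCCCC)c1C(=O)[O-] | intermediate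
19 | 4-(benzyloxy)-2-{4,6-bis(benzyloxy)-3-[(benzyloxy)carbonyl]-2-pentylphenoxy}-6-(hept-1-yn-1-yl)benzoic acid | CCCCCC#Cc1cc(OCc2ccccc2)cc(Oc2c(OCc3ccccc3)cc(OCc3ccccc3)c(C(=O)OCc3ccccc3)c2CCCCC)c1C(=O)O | intermediate
20 | benzyl 4,6-bis(benzyloxy)-3-{[6-(benzyloxy)-1-oxo-3-pentyl-1H-isochromen-8-yl]oxy}-2-pentylbenzoate | CCCCCc1cc2cc(OCc3ccccc3)cc(Oc3c(OCc4ccccc4)cc(OCc4ccccc4)c(C(=O)OCc4ccccc4)c3CCCCC)c2c(=O)o1 | intermediate
21 | 4,6-dihydroxy-3-[(6-hydroxy-1-oxo-3-pentyl-1H-isochromen-8-yl)oxy]-2-pentylbenzoic acid (CNP0439913.0) | CCCCCc1cc2cc(O)cc(Oc3c(O)cc(O)c(C(=O)O)c3CCCCC)c2c(=O)o1 | target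

Total step count: 9. Longest linear sequence: 6 steps (4, 5, 6, 7, 8, 9; the branch 1, 2, 3, 7, 8, 9 is equally long).

Steps most likely to fail

Step 7 (new method). Three things may go wrong. The aryl anion may be protonated before it meets CO2, the phenoxide may add at the wrong aryne carbon, or CO2 may hold back the phenoxide as its hemicarbonate. The fallback uses known chemistry, nucleophilic aromatic substitution in place of the aryne, and runs from 13 back to 19. Commercial 3-bromo-5-fluorophenol (Oc1cc(F)cc(Br)c1) is benzylated (BnBr, K2CO3, DMF) to 1-(benzyloxy)-3-bromo-5-fluorobenzene F1. LDA in THF at −78 °C removes the proton between the two halogens, and DMF gives 4-(benzyloxy)-2-bromo-6-fluorobenzaldehyde F2. Phenol 13 displaces the fluoride ortho to the formyl group (K2CO3, DMF, 100 °C) to give the bromo aldehyde diaryl ether F3. Sonogashira coupling with 7 (PdCl2(PPh3)2, CuI, Et3N, 60 °C) gives the alkynyl aldehyde diaryl ether F4. Pinnick oxidation (NaClO2, NaH2PO4, 2-methylbut-2-ene, t-BuOH–H2O) returns to acid 19.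

Step 8. Closure may run partly 5-exo-dig onto the inner alkyne carbon, or the crowded, twisted carboxyl group may react sluggishly. The fallback replaces π-acid catalysis by electrophilic halocyclisation followed by reduction, and runs from 19 back to 20. Iodolactonisation (I2, NaHCO3, MeCN, rt) opens the iodonium ion at the pentyl-bearing carbon and should give the protected 4-iodoisocoumarin F5. Homogeneous palladium-catalysed formate reduction (Pd(OAc)2, PPh3, HCO2H, Et3N, DMF, 60 °C) removes the iodine without touching the benzyl groups and returns to 20.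

Step 9. The C3=C4 bond may be saturated alongside debenzylation, or the freed acid may lose CO2 during isolation. The fallback is Lewis-acid debenzylation instead of hydrogenation, from 20 directly to 21. It uses BCl3 (excess) and pentamethylbenzene as a non-basic cation scavenger in CH2Cl2 at −78 to −20 °C, followed by a cold methanol quench. No hydrogen is present, so the enol-lactone alkene is not at risk. This way makes no new compound, entry F0.

Further compounds
F1 | step 7 | 1-(benzyloxy)-3-bromo-5-fluorobenzene | Fc1cc(Br)cc(OCc2ccccc2)c1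
F2 | step 7 | 4-(benzyloxy)-2-bromo-6-fluorobenzaldehyde | O=Cc1c(F)cc(OCc2ccccc2)cc1Br
F3 | step 7 | benzyl 4,6-bis(benzyloxy)-3-[5-(benzyloxy)-3-bromo-2-formylphenoxy]-2-pentylbenzoate | CCCCCc1c(Oc2cc(OCc3ccccc3)cc(Br)c2C=O)c(OCc2ccccc2)cc(OCc2ccccc2)c1C(=O)OCc1ccccc1
F4 | step 7 | benzyl 4,6-bis(benzyloxy)-3-[5-(benzyloxy)-2-formyl-3-(hept-1-yn-1-yl)phenoxy]-2-pentylbenzoate | CCCCCC#Cc1cc(OCc2ccccc2)cc(Oc2c(OCc3ccccc3)cc(OCc3ccccc3)c(C(=O)OCc3ccccc3)c2CCCCC)c1C=O
F5 | step 8 | benzyl 4,6-bis(benzyloxy)-3-{[6-(benzyloxy)-4-iodo-1-oxo-3-pentyl-1H-isochromen-8-yl]oxy}-2-pentylbenzoate | CCCCCc1oc(=O)c2c(Oc3c(OCc4ccccc4)cc(OCc4ccccc4)c(C(=O)OCc4ccccc4)c3CCCCC)cc(OCc3ccccc3)cc2c1I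
F0 | step 9 | none | none
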